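**Plan**

Carotenoid numbering is used: ring A = C1 (gem-dimethyl), C2, C3 (ketone), C4=C5 (5-methyl), C6 (exocyclic C6=C7); chain C7 to C15 and C15' to C7'; ring B = C1' to C6' with the C3' hydroxyl.
Cuts: C10'–C11' together with C9'–CH3 in one three-component event; then C11=C12 (Wittig), C11'=C12' (one-carbon iodo-olefination), C6–C7 (acetylide addition, with C8=O arising by a Meyer–Schuster shift) and C6'–C7' (diynide addition).
Enabling feature: the trisubstituted C9'(CH3)=C10'H alkene has its methyl cis to the C10'–C11' bond and sits on the C7'≡C8' alkyne of ring B. It is therefore the retron of a syn-methylmetalation of a terminal 1,3-diyne whose metal-bearing C10' is cross-coupled in the same flask; the internal C7'≡C8' alkyne is shielded by the C5' methyl and the C1' gem-dimethyl group.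
Forward, fragment 1 (C26): ring A is taken intact from ketoisophorone (ketal at the future C3), then enynol acetylide addition at the future C6, Meyer–Schuster rearrangement and deketalisation, C15 phosphonium salt, and Wittig reaction with the C11 iodo-tetraenal made by mono-Takai olefination of the C10 dialdehyde.
Forward, fragment 2 precursor (C13): ring B is taken intact from (4R,6R)-actinol by silylation, butadiynide addition, dehydration and desilylation to the terminal diyne. The last step methylaluminates this diyne and couples it with the C26 iodide to give the unprotected target; no ring is formed in the route.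
Stereochemistry: C3' (R) from actinol; 9'E from syn-carboalumination; 11'E from the Takai reaction; 13E, 15E, 13'E from the C10 dialdehyde; 9E from the commercial (E)-enynol; 11E from the Wittig step with thermal convergence; 6Z from the thermodynamically controlled Meyer–Schuster step.

Key step: step 11

Assumption: the 6Z geometry of the exocyclic C6=C7 bond (C8 acyl group syn to C5, anti to the C1 gem-dimethyl group) is taken to be the thermodynamically preferred arrangement of the cross-conjugated dienedione, so that acid, phosphine or heat anywhere in the route converges on it.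

**Route**

Step 1
Reactants: 1 ketoisophorone (2,6,6-trimethylcyclohex-2-ene-1,4-dione)
Product: 2 7,9,9-trimethyl-1,4-dioxaspiro[4.5]dec-6-en-8-one
Conditions: HOCH2CH2OH (1.5 equiv), p-TsOH·H2O (cat), toluene, reflux, Dean–Stark
Reagents that add atoms: ethylene glycol OCCO
Why: Acid-catalysed ketalisation should occur only at the less hindered carbonyl flanked by CH= and CH2 (future C3), because the other carbonyl (future C6) is flanked by the gem-dimethyl carbon and the methyl-bearing alkene carbon.

Step 2
Reactants: 2 7,9,9-trimethyl-1,4-dioxaspiro[4.5]dec-6-en-8-one; 3 (E)-3-methylpent-2-en-4-yn-1-ol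
Product: 5 8-[(3E)-5-hydroxy-3-methylpent-3-en-1-yn-1-yl]-7,9,9-trimethyl-1,4-dioxaspiro[4.5]dec-6-en-8-ol (racemic), via dilithio enynolate 4 (not isolated)
Conditions: 3, n-BuLi (2 equiv per 3), THF, −78 → 0 °C; then 2, −78 °C → rt; H2O
Reagents that add atoms: none
Why: 1,2-Addition of a lithium acetylide to a hindered enone (the reaction type used for abscisic-acid-type carbinols) should join C6 to C7 without conjugate addition, the second lithium protecting the primary hydroxyl as its alkoxide, and the new racemic carbinol centre is erased in step 3.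

Step 3
Reactants: 5 8-[(3E)-5-hydroxy-3-methylpent-3-en-1-yn-1-yl]-7,9,9-trimethyl-1,4-dioxaspiro[4.5]dec-6-en-8-ol
Product: 7 (4Z)-4-[(3E)-5-hydroxy-3-methyl-2-oxopent-3-en-1-ylidene]-3,5,5-trimethylcyclohex-2-en-1-one, via ketal dienone 6 (not isolated)
Conditions: Ph3PAuNTf2 (2 mol %), MeOH (1 equiv), toluene, rt; then 1 M HCl, THF, rt
Reagents that add atoms: water O
Why: Gold-catalysed Meyer–Schuster rearrangement (methanol-assisted 1,3-shift of the tertiary propargylic oxygen from C6 to C8 by cationic monovalent gold; a Rupe-type enyne cannot form because C1 is quaternary and C5 is sp2) followed by acid hydrolysis of the dioxolane should give the cross-conjugated dienedione, and the exocyclic C6=C7 bond is expected to settle under the acidic conditions on the 6Z geometry that keeps the C8 acyl group away from the C1 gem-dimethyl group.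

Step 4
Reactants: 7 (4Z)-4-[(3E)-5-hydroxy-3-methyl-2-oxopent-3-en-1-ylidene]-3,5,5-trimethylcyclohex-2-en-1-one
Product: 9 [(2E)-3-methyl-4-oxo-5-[(1Z)-2,6,6-trimethyl-4-oxocyclohex-2-en-1-ylidene]pent-2-en-1-yl]triphenylphosphonium bromide, via allylic bromide 8 (not isolated)
Conditions: CBr4, PPh3 (1.1 equiv each), CH2Cl2, 0 °C; then PPh3 (1.5 equiv), rt, dark
Reagents that add atoms: carbon tetrabromide BrC(Br)(Br)Br; triphenylphosphine c1ccc(cc1)P(c1ccccc1)c1ccccc1
Why: Appel bromination of the primary allylic alcohol (SN2, no allylic transposition) followed by SN2 quaternisation of triphenylphosphine by the allylic bromide should give the Wittig salt under neutral conditions that the dienedione tolerates.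

Step 5
Reactants: 10 (2E,4E,6E)-2,7-dimethylocta-2,4,6-trienedial (C10 dialdehyde)
Product: 11 (2E,4E,6E,8E)-9-iodo-2,7-dimethylnona-2,4,6,8-tetraenal
Conditions: CHI3 (0.7 equiv), CrCl2 (4.5 equiv), THF/1,4-dioxane, 0 °C → rt, dark; excess 10 recovered
Reagents that add atoms: iodoform IC(I)I
Why: Takai olefination (E-selective addition–elimination of the geminal dichromium reagent formed from CHI3 and divalent chromium) with the haloform as limiting reagent should convert one of the two equivalent formyl groups into the E-iodoalkene, the unreacted dialdehyde and the bis-iodide being separable by polarity.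

Step 6
Reactants: 9 [(2E)-3-methyl-4-oxo-5-[(1Z)-2,6,6-trimethyl-4-oxocyclohex-2-en-1-ylidene]pent-2-en-1-yl]triphenylphosphonium bromide; 11 (2E,4E,6E,8E)-9-iodo-2,7-dimethylnona-2,4,6,8-tetraenal
Product: 14 (4Z)-4-[(3E,5E,7E,9E,11E,13E)-14-iodo-3,7,12-trimethyl-2-oxotetradeca-3,5,7,9,11,13-hexaen-1-ylidene]-3,5,5-trimethylcyclohex-2-en-1-one (C26 iodide), via phosphorus ylide 12 (not isolated), via 11Z isomer 13 (not isolated)
Conditions: NaOMe (1.05 equiv), CH2Cl2/MeOH, −10 °C → rt, dark; then EtOH, 70 °C, argon, dark
Reagents that add atoms: none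
Why: Wittig olefination of the vinylogous acyl-stabilised ylide with the polyenal (the C15 plus C10 type of coupling of carotenoid manufacture) should form C11=C12, and the congested 11Z isomer, destabilised by the clash of H10 with the C13 methyl group, should converge thermally on 11E while the C–I bond and the other alkenes are left alone.

Step 7
Reactants: 15 (4R,6R)-4-hydroxy-2,2,6-trimethylcyclohexan-1-one (actinol)
Product: 16 (4R,6R)-4-[(tert-butyldimethylsilyl)oxy]-2,2,6-trimethylcyclohexan-1-one
Conditions: TBSCl, imidazole, DMF, rt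
Reagents that add atoms: tert-butyldimethylsilyl chloride CC(C)(C)[Si](C)(C)Cl
Why: Standard imidazole-mediated silylation of the secondary alcohol should protect the future C3' hydroxyl for the organolithium and dehydration steps without touching the hindered ketone or the carbinol stereocentre.

Step 8
Reactants: 16 (4R,6R)-4-[(tert-butyldimethylsilyl)oxy]-2,2,6-trimethylcyclohexan-1-one; 17 1,4-bis(trimethylsilyl)buta-1,3-diyne
Product: 19 (4R,6R)-4-[(tert-butyldimethylsilyl)oxy]-2,2,6-trimethyl-1-[4-(trimethylsilyl)buta-1,3-diyn-1-yl]cyclohexan-1-ol (mixture of C1 epimers), via lithium silylbutadiynide 18 (not isolated)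
Conditions: 17, MeLi·LiBr (1 equiv), THF, rt; then 16, −78 → 0 °C; H2O
Reagents that add atoms: none
Why: Monodesilylation of the bis-silyl diyne by MeLi gives the lithium butadiynide, whose 1,2-addition to the hindered ketone (acetylide addition) should install all four carbons C7' to C10' at once, the configuration of the new carbinol carbon being irrelevant because it becomes sp2 in step 9.

Step 9
Reactants: 19 (4R,6R)-4-[(tert-butyldimethylsilyl)oxy]-2,2,6-trimethyl-1-[4-(trimethylsilyl)buta-1,3-diyn-1-yl]cyclohexan-1-ol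
Product: 20 tert-butyldimethyl{[(1R)-3,5,5-trimethyl-4-[4-(trimethylsilyl)buta-1,3-diyn-1-yl]cyclohex-3-en-1-yl]oxy}silane
Conditions: POCl3, pyridine, 90 °C
Reagents that add atoms: none
Why: POCl3/pyridine dehydration of the activated tertiary propargylic alcohol (the standard route to alkynyl-cyclohexene end groups) can only give the tetrasubstituted C5'=C6' alkene, because C1' is quaternary and the only β-hydrogen is on C5', and the remote C3' stereocentre is not affected.

Step 10
Reactants: 20 tert-butyldimethyl{[(1R)-3,5,5-trimethyl-4-[4-(trimethylsilyl)buta-1,3-diyn-1-yl]cyclohex-3-en-1-yl]oxy}silane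
Product: 21 (1R)-4-(buta-1,3-diyn-1-yl)-3,5,5-trimethylcyclohex-3-en-1-ol
Conditions: Bu4NF (2.5 equiv), wet THF, 0 °C → rt; kept and used at once as a solution
Reagents that add atoms: none
Why: Fluoride should cleave both the C(sp)–Si and the O–Si bond through pentacoordinate silicates to unveil the terminal 1,3-diyne and the free C3' alcohol in one operation, the sensitive diyne being kept in solution.

Step 11
Reactants: 21 (1R)-4-(buta-1,3-diyn-1-yl)-3,5,5-trimethylcyclohex-3-en-1-ol; 14 (4Z)-4-[(3E,5E,7E,9E,11E,13E)-14-iodo-3,7,12-trimethyl-2-oxotetradeca-3,5,7,9,11,13-hexaen-1-ylidene]-3,5,5-trimethylcyclohex-2-en-1-one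
Product: 24 target carotenoid CNP0205386.1 (6Z,9E,11E,13E,15E,13'E,11'E,9'E,3'R), via alkenylalane 22 (not isolated), via alkenylzinc chloride 23 (not isolated)
Conditions: 21 (1.4 equiv), Me3Al (4 equiv), Cp2ZrCl2 (0.3 equiv), H2O (1 equiv), CH2Cl2, −25 → 0 °C; volatiles removed in vacuo; THF, ZnCl2 (1.4 equiv), then 14 (1.0 equiv), Pd2(dba)3 (2.5 mol %), P(2-furyl)3 (10 mol %), rt, dark; aqueous potassium sodium tartrate
Reagents that add atoms: trimethylaluminium C[Al](C)C
Why: Mechanism: Me3Al first converts the C3' hydroxyl into its dimethylaluminium alkoxide (a temporary protecting group removed on work-up), then Zr-catalysed syn-methylalumination (Negishi carboalumination) adds CH3 to C9' and Al to the terminal C10' to give alkenylalane 22; after removal of excess Me3Al, transmetalation to zinc (23) and a Negishi cross-coupling cycle (oxidative addition of zerovalent palladium into the C11'–I bond of 14, Zn-to-Pd transmetalation, reductive elimination) should forge the C10'–C11' bond with retention at both alkenes. The closest known reaction type is the one-pot Zr-catalysed carboalumination/Pd- and Zn-catalysed alkenyl–alkenyl coupling of terminal (including conjugated) alkynes with alkenyl iodides used for polyene assembly. No ring is closed and no stereocentre is created; the new stereogenic element, the C9'=C10' double bond, is fixed as 9'E by the syn (cis) mode of the Me–Al addition, and C3' and the 11'E geometry of the iodide are carried through unchanged. The step needs regioselectivity (Al on C10'), site selectivity (terminal alkyne only) and chemoselectivity (C–I coupling without carbonyl attack): the bimetallic Zr–Al addition places the metal on the unsubstituted terminal carbon, the internal C7'≡C8' alkyne is disubstituted and shielded by the C5' methyl and C1' gem-dimethyl groups of ring B, and the two ketones of 14 are conjugated, hindered carbonyls that alkenylzinc and THF-complexed alkenylalane species should not attack at room temperature once free Me3Al has been evaporated. In a single operation the step thus installs the C9' methyl group, the 9'E geometry and the fragment-joining bond and delivers the unprotected target.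

**Compound list**

1 | ketoisophorone (2,6,6-trimethylcyclohex-2-ene-1,4-dione) | CC1=CC(=O)CC(C)(C)C1=O | starting material
2 | 7,9,9-trimethyl-1,4-dioxaspiro[4.5]dec-6-en-8-one | CC1=CC2(OCCO2)CC(C)(C)C1=O | intermediate
3 | (E)-3-methylpent-2-en-4-yn-1-ol | C#C/C(C)=C/CO | starting material
4 | dilithio derivative of 3 (lithium acetylide and lithium alkoxide; not isolated) | [Li]C#C/C(C)=C/CO[Li] | intermediate
5 | 8-[(3E)-5-hydroxy-3-methylpent-3-en-1-yn-1-yl]-7,9,9-trimethyl-1,4-dioxaspiro[4.5]dec-6-en-8-ol (racemic) | CC1=CC2(OCCO2)CC(C)(C)C1(O)C#C/C(C)=C/CO | intermediate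
6 | (8Z)-8-[(3E)-5-hydroxy-3-methyl-2-oxopent-3-en-1-ylidene]-7,9,9-trimethyl-1,4-dioxaspiro[4.5]dec-6-ene (not isolated) | CC1=CC2(OCCO2)CC(C)(C)/C1=C/C(=O)/C(C)=C/CO | intermediate
7 | (4Z)-4-[(3E)-5-hydroxy-3-methyl-2-oxopent-3-en-1-ylidene]-3,5,5-trimethylcyclohex-2-en-1-one | CC1=CC(=O)CC(C)(C)/C1=C/C(=O)/C(C)=C/CO | intermediate
8 | (4Z)-4-[(3E)-5-bromo-3-methyl-2-oxopent-3-en-1-ylidene]-3,5,5-trimethylcyclohex-2-en-1-one (not isolated) | CC1=CC(=O)CC(C)(C)/C1=C/C(=O)/C(C)=C/CBr | intermediate
9 | [(2E)-3-methyl-4-oxo-5-[(1Z)-2,6,6-trimethyl-4-oxocyclohex-2-en-1-ylidene]pent-2-en-1-yl]triphenylphosphonium bromide | CC1=CC(=O)CC(C)(C)/C1=C/C(=O)/C(C)=C/C[P+](c1ccccc1)(c1ccccc1)c1ccccc1.[Br-] | intermediate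
10 | (2E,4E,6E)-2,7-dimethylocta-2,4,6-trienedial | O=C/C(C)=C/C=C/C=C(C)/C=O | starting material
11 | (2E,4E,6E,8E)-9-iodo-2,7-dimethylnona-2,4,6,8-tetraenal | O=C/C(C)=C/C=C/C=C(C)/C=C/I | intermediate
12 | phosphorus ylide of 9 (not isolated) | CC1=CC(=O)CC(C)(C)/C1=C/C(=O)/C(C)=C/C=P(c1ccccc1)(c1ccccc1)c1ccccc1 | intermediate
13 | 11Z isomer of 14 (not isolated) | CC1=CC(=O)CC(C)(C)/C1=C/C(=O)/C(C)=C/C=C\C(C)=C\C=C\C=C(C)\C=C\I | intermediate
14 | (4Z)-4-[(3E,5E,7E,9E,11E,13E)-14-iodo-3,7,12-trimethyl-2-oxotetradeca-3,5,7,9,11,13-hexaen-1-ylidene]-3,5,5-trimethylcyclohex-2-en-1-one | CC1=CC(=O)CC(C)(C)/C1=C/C(=O)/C(C)=C/C=C/C(C)=C/C=C/C=C(C)/C=C/I | intermediate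
15 | (4R,6R)-4-hydroxy-2,2,6-trimethylcyclohexan-1-one (actinol) | C[C@@H]1C[C@@H](O)CC(C)(C)C1=O | starting material
16 | (4R,6R)-4-[(tert-butyldimethylsilyl)oxy]-2,2,6-trimethylcyclohexan-1-one | C[C@@H]1C[C@@H](O[Si](C)(C)C(C)(C)C)CC(C)(C)C1=O | intermediate
17 | 1,4-bis(trimethylsilyl)buta-1,3-diyne | C[Si](C)(C)C#CC#C[Si](C)(C)C | starting material
18 | lithium 4-(trimethylsilyl)buta-1,3-diyn-1-ide (not isolated) | [Li]C#CC#C[Si](C)(C)C | intermediate
19 | (4R,6R)-4-[(tert-butyldimethylsilyl)oxy]-2,2,6-trimethyl-1-[4-(trimethylsilyl)buta-1,3-diyn-1-yl]cyclohexan-1-ol (C1 epimers) | C[C@@H]1C[C@@H](O[Si](C)(C)C(C)(C)C)CC(C)(C)C1(O)C#CC#C[Si](C)(C)C | intermediate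
20 | tert-butyldimethyl{[(1R)-3,5,5-trimethyl-4-[4-(trimethylsilyl)buta-1,3-diyn-1-yl]cyclohex-3-en-1-yl]oxy}silane | C[Si](C)(C)C#CC#CC1=C(C)C[C@@H](O[Si](C)(C)C(C)(C)C)CC1(C)C | intermediate
21 | (1R)-4-(buta-1,3-diyn-1-yl)-3,5,5-trimethylcyclohex-3-en-1-ol | C#CC#CC1=C(C)C[C@@H](O)CC1(C)C | intermediate
22 | (E)-alkenyl(dimethyl)alane from syn-methylalumination of 21, C3' oxygen as dimethylaluminium alkoxide (not isolated) | C[Al](C)/C=C(\C)C#CC1=C(C)C[C@@H](O[Al](C)C)CC1(C)C | intermediate
23 | corresponding (E)-alkenylzinc chloride (not isolated) | Cl[Zn]/C=C(\C)C#CC1=C(C)C[C@@H](O[Al](C)C)CC1(C)C | intermediate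
24 | target: ring A 3,5,5-trimethyl-4-ylidenecyclohex-2-en-1-one joined through the 6Z exocyclic alkene, the C8 ketone, the all-E C9 to C10' polyene (methyls on C9, C13, C13', C9') and the C7'≡C8' alkyne to ring B, (3'R)-3'-hydroxy-trimethylcyclohexenyl | CC1=CC(=O)CC(C)(C)/C1=C/C(=O)/C(C)=C/C=C/C(C)=C/C=C/C=C(C)/C=C/C=C(\C)C#CC1=C(C)C[C@@H](O)CC1(C)C | target

**Summary**

Total step count: 11.
Longest linear sequence: 6 steps (steps 1, 2, 3, 4, 6, 11); the ring B branch is 5 steps (7, 8, 9, 10, 11) and step 5 is a one-step side branch.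

Steps most likely to fail:

Step 11. Residual Al–CH3 or alkenyl-metal species may add to the dienedione of 14 in a 1,2- or conjugate sense. The terminal diyne may also undergo C–H alumination or oligomerise before carbometalation, and methyl may transfer to palladium in place of the alkenyl group. The fallback separates carbometalation from coupling and uses a carbonyl-inert nucleophile. Setting out from 21, the same Zr-catalysed methylalumination is run, and the alkenylalane is quenched with 2-methoxy-4,4,5,5-tetramethyl-1,3,2-dioxaborolane to give, after aqueous work-up, the isolable alkenyl pinacol boronate (1R)-3,5,5-trimethyl-4-[(3E)-3-methyl-4-(4,4,5,5-tetramethyl-1,3,2-dioxaborolan-2-yl)but-3-en-1-yn-1-yl]cyclohex-3-en-1-ol F1. Suzuki–Miyaura coupling of this boronate with 14 (Pd(PPh3)4, TlOEt, THF/H2O, rt, dark) comes back to the route at 24.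

Step 3. The gold-bound pentadienyl cation may divert into a Nazarov-type cyclisation, or the doubly allylic–propargylic alcohol may undergo 1,3-transposition toward C4; convergence of the C6=C7 geometry may also be incomplete. The fallback replaces the redox-neutral shift by a reduction and an oxidative transposition. Setting out from 5, anti-hydroalumination with NaAlH2(OCH2CH2OMe)2 (THF, 0 °C → rt, directed by the propargylic alkoxide) gives the dienediol 8-[(1E,3E)-5-hydroxy-3-methylpenta-1,3-dien-1-yl]-7,9,9-trimethyl-1,4-dioxaspiro[4.5]dec-6-en-8-ol F2. Pyridinium chlorochromate (NaOAc, CH2Cl2) then effects the Babler–Dauben oxidative 1,3-transposition of the tertiary alcohol, expected toward the secondary C8 and not the neopentylic C4. It also oxidises the primary allylic alcohol, giving the keto-enal (2E)-3-methyl-4-oxo-5-[(8Z)-7,9,9-trimethyl-1,4-dioxaspiro[4.5]dec-6-en-8-ylidene]pent-2-enal F3. Aldehyde-selective reduction with NaBH(OAc)3 comes back to the route at 6, which is deketalised to 7 as in step 3.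

Step 6. The highly stabilised ylide may react sluggishly with the polyenal, or the base may trigger self-condensation (Michael addition to the dienedione, enolisation at C2); thermal 11Z to 11E convergence may be incomplete. The fallback reverses the polarity of the olefination. Setting out from 7 and 11, Dess–Martin oxidation of 7 gives the keto-enal (2E)-3-methyl-4-oxo-5-[(1Z)-2,6,6-trimethyl-4-oxocyclohex-2-en-1-ylidene]pent-2-enal F4. NaBH4 (EtOH, −20 °C) reduces 11 to (2E,4E,6E,8E)-9-iodo-2,7-dimethylnona-2,4,6,8-tetraen-1-ol F5, and Ph3P·HBr (MeOH, rt) converts this into [(2E,4E,6E,8E)-9-iodo-2,7-dimethylnona-2,4,6,8-tetraen-1-yl]triphenylphosphonium bromide F6. Wittig reaction of the more reactive polyenyl ylide of this salt with the keto-enal (NaOMe, CH2Cl2/MeOH, then thermal convergence) comes back to the route at 14.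

**Further compounds**

F1 | step 11 | (1R)-3,5,5-trimethyl-4-[(3E)-3-methyl-4-(4,4,5,5-tetramethyl-1,3,2-dioxaborolan-2-yl)but-3-en-1-yn-1-yl]cyclohex-3-en-1-ol | CC1(C)OB(OC1(C)C)/C=C(\C)C#CC1=C(C)C[C@@H](O)CC1(C)C
F2 | step 3 | 8-[(1E,3E)-5-hydroxy-3-methylpenta-1,3-dien-1-yl]-7,9,9-trimethyl-1,4-dioxaspiro[4.5]dec-6-en-8-ol | CC1=CC2(OCCO2)CC(C)(C)C1(O)/C=C/C(C)=C/CO
F3 | step 3 | (2E)-3-methyl-4-oxo-5-[(8Z)-7,9,9-trimethyl-1,4-dioxaspiro[4.5]dec-6-en-8-ylidene]pent-2-enal | CC1=CC2(OCCO2)CC(C)(C)/C1=C/C(=O)/C(C)=C/C=O
F4 | step 6 | (2E)-3-methyl-4-oxo-5-[(1Z)-2,6,6-trimethyl-4-oxocyclohex-2-en-1-ylidene]pent-2-enal | CC1=CC(=O)CC(C)(C)/C1=C/C(=O)/C(C)=C/C=O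
F5 | step 6 | (2E,4E,6E,8E)-9-iodo-2,7-dimethylnona-2,4,6,8-tetraen-1-ol | OC/C(C)=C/C=C/C=C(C)/C=C/I
F6 | step 6 | [(2E,4E,6E,8E)-9-iodo-2,7-dimethylnona-2,4,6,8-tetraen-1-yl]triphenylphosphonium bromide | [Br-].I/C=C/C(C)=C/C=C/C=C(C)/C[P+](c1ccccc1)(c1ccccc1)c1ccccc1
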